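**Assumption:** the target is the trans-(2S,3S) isomer encoded by the SMILES; compounds 1, 4, 9 and 11 and all reagents are taken as commercially available.

## Retrosynthetic overview

1. Target 13 ⇐ global desilylation ⇐ Suzuki attachment of the (E)-3-oxypropenyl chain to aryl bromide 10.
2. Key disconnection (C2–aryl bond, not the usual C–O bonds): 10 ⇐ trans-selective Friedel–Crafts C-arylation of a chiral 1,4-benzodioxan-2-yl oxocarbenium ion (from acetoxy acetal 8) by unprotected 2,6-dimethoxyphenol 9.
3. 8 ⇐ aryl lactone 7 (reductive acetylation) ⇐ aryl formate 6 ⇐ Baeyer–Villiger of aldehyde 5; the CHO is a latent O1 phenol, so the two catechol oxygens are differentiated from the start.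
4. C3 stereocentre and C3–O4 bond: Mitsunobu inversion of D-glycerate-derived α-hydroxy ester 3 with 5-bromo-o-vanillin 4.
5. Ring order: benzo ring bought (4) → dioxanone ring closed (step 5) → bought syringyl ring attached to the finished heterocycle (step 7) → side chain.

## Route

**Step 1**
Reactants: 1, methyl (R)-2,2-dimethyl-1,3-dioxolane-4-carboxylate
Product: 2, methyl (R)-2,3-dihydroxypropanoate
Conditions: Dowex 50W (H+), MeOH, rt → 40 °C
Reagents that add atoms: none
Why: Acid-catalysed acetonide methanolysis (transketalisation) leaves the stereocentre untouched.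

**Step 2**
Reactants: 2, methyl (R)-2,3-dihydroxypropanoate
Product: 3, methyl (R)-3-[(tert-butyldiphenylsilyl)oxy]-2-hydroxypropanoate
Conditions: TBDPSCl (1.05 equiv), imidazole, CH2Cl2, −10 → 0 °C
Reagents that add atoms: TBDPSCl, CC(C)(C)[Si](Cl)(c1ccccc1)c1ccccc1
Why: Selective silylation of the primary OH over the hindered, less nucleophilic α-hydroxy-ester OH.

**Step 3**
Reactants: 3, methyl (R)-3-[(tert-butyldiphenylsilyl)oxy]-2-hydroxypropanoate; 4, 5-bromo-2-hydroxy-3-methoxybenzaldehyde
Product: 5, methyl (S)-2-(4-bromo-2-formyl-6-methoxyphenoxy)-3-[(tert-butyldiphenylsilyl)oxy]propanoate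
Conditions: PPh3, DIAD, THF, 0 °C → rt
Reagents that add atoms: none
Why: Mitsunobu etherification of an acidic salicylaldehyde-type phenol with a secondary α-hydroxy ester goes by SN2 inversion, turning (R)-C–OH into (S)-C–OAr; this sets C3 of the target.

**Step 4**
Reactants: 5, methyl (S)-2-(4-bromo-2-formyl-6-methoxyphenoxy)-3-[(tert-butyldiphenylsilyl)oxy]propanoate
Product: 6, methyl (S)-2-[4-bromo-2-(formyloxy)-6-methoxyphenoxy]-3-[(tert-butyldiphenylsilyl)oxy]propanoate (used crude)
Conditions: mCPBA (1.5 equiv), CH2Cl2, rt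
Reagents that add atoms: mCPBA, O=C(OO)c1cccc(Cl)c1 (one O)
Why: Baeyer–Villiger (Dakin-type) oxidation; aryl migration is favoured by the ortho-alkoxy donor, as for 2,3-dimethoxybenzaldehyde, and installs O1 at the correct carbon.

**Step 5**
Reactants: 6, the aryl formate
Product: 7, (3S)-7-bromo-3-{[(tert-butyldiphenylsilyl)oxy]methyl}-5-methoxy-2,3-dihydro-1,4-benzodioxin-2-one
Conditions: CSA (10 mol %), MeOH (3 equiv), toluene, 60 → 100 °C, distil off HCO2Me/MeOH
Reagents that add atoms: none
Why: Acid-catalysed transesterification cascade (formate methanolysis, then six-membered lactonisation driven by methanol removal); no base is present, so the α-aryloxy stereocentre is not enolised.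

**Step 6**
Reactants: 7, the lactone
Product: 8, (3S)-7-bromo-3-{[(tert-butyldiphenylsilyl)oxy]methyl}-5-methoxy-2,3-dihydro-1,4-benzodioxin-2-yl acetate (C2 epimer mixture, both usable)
Conditions: DIBAL-H (1.2 equiv), CH2Cl2, −78 °C; then pyridine, DMAP, Ac2O, −78 → −20 °C
Reagents that add atoms: acetic anhydride, CC(=O)OC(C)=O
Why: Rychnovsky reductive acetylation traps the aluminium hemiacetal as the α-acetoxy ether at low temperature, so the epimerisable free α-aryloxy aldehyde is never liberated.

**Step 7 (key step)**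
Reactants: 8, the acetoxy acetal; 9, 2,6-dimethoxyphenol (1.5 equiv)
Product: 10, 4-[(2S,3S)-7-bromo-3-{[(tert-butyldiphenylsilyl)oxy]methyl}-5-methoxy-2,3-dihydro-1,4-benzodioxin-2-yl]-2,6-dimethoxyphenol
Conditions: BF3·OEt2 (2 equiv), CH2Cl2, −78 → −20 °C; brief warming to 0 °C if cis isomer is present; NaHCO3 quench
Reagents that add atoms: none
Why: Proposed new method: BF3 ionises the anomeric acetate to a 1,4-benzodioxan-2-yl oxocarbenium ion, which is attacked by C4 of 9 (para to the free OH, both ortho sites blocked) anti to the bulky C3 CH2OTBDPS group to give the 2,3-trans product and set C2 as S, and any cis isomer or O-aryl acetal can re-ionise (p-hydroxybenzyl aryl ether) and funnel to the diequatorial trans isomer; the closest known reactions are Lewis-acid aryl C-glycosylation of glycosyl acetates with phenols and Friedel–Crafts arylation of 2-acyloxy/alkoxychromans.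

**Step 8**
Reactants: 10, the aryl bromide; 11, (E)-tert-butyldimethyl{[3-(4,4,5,5-tetramethyl-1,3,2-dioxaborolan-2-yl)prop-2-en-1-yl]oxy}silane
Product: 12, 4-[(2S,3S)-7-{(E)-3-[(tert-butyldimethylsilyl)oxy]prop-1-en-1-yl}-3-{[(tert-butyldiphenylsilyl)oxy]methyl}-5-methoxy-2,3-dihydro-1,4-benzodioxin-2-yl]-2,6-dimethoxyphenol
Conditions: Pd(OAc)2 (5 mol %), SPhos (10 mol %), K3PO4, THF/H2O (10:1), 50 °C, degassed
Reagents that add atoms: none
Why: Suzuki–Miyaura coupling of an unhindered aryl bromide with an (E)-alkenyl boronate retains alkene geometry and tolerates the free phenol and both silyl ethers.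

**Step 9**
Reactants: 12, the bis-silyl ether
Product: 13, 4-[(2S,3S)-3-(hydroxymethyl)-7-[(E)-3-hydroxyprop-1-en-1-yl]-5-methoxy-2,3-dihydro-1,4-benzodioxin-2-yl]-2,6-dimethoxyphenol (target)
Conditions: TBAF (3 equiv), AcOH (3 equiv), THF, 0 °C → rt
Reagents that add atoms: none
Why: Fluoride desilylation removes TBS and TBDPS; AcOH buffering avoids phenoxide-driven opening of the p-hydroxybenzyl aryl ether, so neither stereocentre is disturbed.

## Compound list

1 | methyl (R)-2,2-dimethyl-1,3-dioxolane-4-carboxylate | COC(=O)[C@H]1COC(C)(C)O1 | starting material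
2 | methyl (R)-2,3-dihydroxypropanoate | COC(=O)[C@H](O)CO | intermediate
3 | methyl (R)-3-[(tert-butyldiphenylsilyl)oxy]-2-hydroxypropanoate | COC(=O)[C@H](O)CO[Si](c1ccccc1)(c1ccccc1)C(C)(C)C | intermediate
4 | 5-bromo-2-hydroxy-3-methoxybenzaldehyde | O=Cc1cc(Br)cc(OC)c1O | starting material
5 | methyl (S)-2-(4-bromo-2-formyl-6-methoxyphenoxy)-3-[(tert-butyldiphenylsilyl)oxy]propanoate | COC(=O)[C@@H](Oc1c(C=O)cc(Br)cc1OC)CO[Si](c1ccccc1)(c1ccccc1)C(C)(C)C | intermediate
6 | methyl (S)-2-[4-bromo-2-(formyloxy)-6-methoxyphenoxy]-3-[(tert-butyldiphenylsilyl)oxy]propanoate | COC(=O)[C@@H](Oc1c(OC=O)cc(Br)cc1OC)CO[Si](c1ccccc1)(c1ccccc1)C(C)(C)C | intermediate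
7 | (3S)-7-bromo-3-{[(tert-butyldiphenylsilyl)oxy]methyl}-5-methoxy-2,3-dihydro-1,4-benzodioxin-2-one | O=C1Oc2cc(Br)cc(OC)c2O[C@H]1CO[Si](c1ccccc1)(c1ccccc1)C(C)(C)C | intermediate
8 | (3S)-7-bromo-3-{[(tert-butyldiphenylsilyl)oxy]methyl}-5-methoxy-2,3-dihydro-1,4-benzodioxin-2-yl acetate (C2 epimers) | CC(=O)OC1Oc2cc(Br)cc(OC)c2O[C@H]1CO[Si](c1ccccc1)(c1ccccc1)C(C)(C)C | intermediate
9 | 2,6-dimethoxyphenol | COc1cccc(OC)c1O | starting material
10 | 4-[(2S,3S)-7-bromo-3-{[(tert-butyldiphenylsilyl)oxy]methyl}-5-methoxy-2,3-dihydro-1,4-benzodioxin-2-yl]-2,6-dimethoxyphenol | COc1cc([C@@H]2Oc3cc(Br)cc(OC)c3O[C@H]2CO[Si](c4ccccc4)(c5ccccc5)C(C)(C)C)cc(OC)c1O | intermediate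
11 | (E)-tert-butyldimethyl{[3-(4,4,5,5-tetramethyl-1,3,2-dioxaborolan-2-yl)prop-2-en-1-yl]oxy}silane | CC(C)(C)[Si](C)(C)OC/C=C/B1OC(C)(C)C(C)(C)O1 | starting material
12 | 4-[(2S,3S)-7-{(E)-3-[(tert-butyldimethylsilyl)oxy]prop-1-en-1-yl}-3-{[(tert-butyldiphenylsilyl)oxy]methyl}-5-methoxy-2,3-dihydro-1,4-benzodioxin-2-yl]-2,6-dimethoxyphenol | COc1cc([C@@H]2Oc3cc(/C=C/CO[Si](C)(C)C(C)(C)C)cc(OC)c3O[C@H]2CO[Si](c4ccccc4)(c5ccccc5)C(C)(C)C)cc(OC)c1O | intermediate
13 | 4-[(2S,3S)-3-(hydroxymethyl)-7-[(E)-3-hydroxyprop-1-en-1-yl]-5-methoxy-2,3-dihydro-1,4-benzodioxin-2-yl]-2,6-dimethoxyphenol | COc1cc([C@@H]2Oc3cc(/C=C/CO)cc(OC)c3O[C@H]2CO)cc(OC)c1O | target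

## Summary

Total steps: 9. Longest linear sequence: 9 (1 → 13); 4, 9 and 11 enter without prior steps.

Three steps most likely to fail:

1. **Step 7 (Friedel–Crafts on the aryloxy oxocarbenium ion).** Risks are sluggish ionisation, attack through C3 or O of syringol, a second arylation after re-ionisation of 10, and loss of H3 to give the benzodioxine. Fallback: give up the C–C bond formation on the cation. Reduce 7 to the lactol, add 4-(TBSO)-3,5-dimethoxyphenylmagnesium bromide to the ring-opened α-aryloxy aldehyde, then close the C2–O1 bond by acid-mediated SN1 (quinone-methide-type) cycloetherification, which converges on the trans isomer whatever the carbinol configuration.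

2. **Step 3 (Mitsunobu with a 2,6-disubstituted phenol).** Risks are low conversion or elimination of the activated α-hydroxy ester. Fallback: reverse the activation. Convert 3 to its α-triflate (Tf2O, 2,6-lutidine) and alkylate the potassium phenoxide of 4 (K2CO3, MeCN, 0 °C), an SN2 displacement with the same inversion. If that also fails, use SNAr of the alkoxide of ent-3 on 5-bromo-2-fluoro-3-methoxybenzaldehyde, which proceeds with retention.

3. **Step 6 (reductive acetylation of an aryl lactone).** Risks are collapse of the tetrahedral intermediate to aldehyde plus phenoxide, leading to over-reduction or C3 epimerisation. Fallback: stop at the isolated lactol (DIBAL, −78 °C, as for dihydrocoumarins) and change the donor type, either using the lactol directly with TMSOTf in step 7 or converting it to the 2-methoxy acetal (CSA, MeOH/HC(OMe)3). Alternatively, skip the lactone entirely by half-reducing the open phenol ester from step 4 and letting the hydroxy aldehyde cyclise to the same lactol.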